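The earlier runs and the new flask were generated by integration on assumed constants; the scatter is artificial.

The isomer of the product cannot be read from the alpha or delta run, for neither followed it, so the meeting began with a subtraction. Alpha is the flask asked about, followed to 5.00 h; delta is the same charge at 75 °C.

common to all: substrate 0.24 M; spent carrier 5.5 mM
- alpha: salt in the second phase 0.24 M; temperature 90 °C; the very flask that is asked about, followed so far
- delta: salt in the second phase 0.24 M; temperature 75 °C; run made earlier
- flask: salt in the second phase 0.240 M; temperature 90 °C; time 6.0 h; volume of the second phase over the first 1.0

| run | time / h | target / % | substrate / % |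
|---|---|---|---|
| alpha | 0.667 | 43.5 | 51.0 |
| alpha | 1.50 | 65.5 | 21.3 |
| alpha | 3.00 | 72.9 | 6.2 |
| alpha | 5.00 | 71.0 | 1.7 |
| delta | 1.33 | 34.6 | 63.2 |
| delta | 3.00 | 58.2 | 37.4 |
| delta | 6.00 | 70.2 | 12.4 |
| delta | 10.0 | 67.6 | 4.1 |

(standard deviation of a reading: 1 percentage point)

- violet: change nothing and wait 12 h more
- ochre: at 6.0 h take out 90% of the target then present, then wait 12 h
- blue: at 6.0 h raise the temperature by 25 K, then wait 12 h
- grey: at 6.0 h add substrate, 50.0% of the amount charged, then wait 12 h

- target, in percent of the substrate first charged, at 6.0 h
- what to do for the largest gain in target; "none" if nothing gains more than 2 percentage points (violet / ochre / blue / grey / none)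
- target present, with what was taken out counted in, in percent of the substrate first charged, after violet
- target present, with what was taken out counted in, in percent of the substrate first charged, after blue

- in the second phase: salt in the second phase, spent salt in the second phase; everything else is in the first
- charges count per volume of the first phase; a concentration in a rate is the amount of a species over the volume of its own phase; every rate counts per litre of the first phase
- target taken out counts as made
- steps under discussion: target <-> isomer of the product; spent carrier + salt in the second phase <-> fresh carrier + spent salt in the second phase; substrate + fresh carrier -> target + spent carrier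
- the earlier runs hold the two phases in the same ratio of volumes as the flask asked about
- additions bring no volume worth counting

The kineticist took what target and substrate leave of the charge: isomer 20.9% at 3.00 h and 27.3% at 5.00 h. She offered 0.385 for [isomer]/[target]. The process chemist objected that this ratio was still climbing.

So she put it back in. The isomer gained over that stretch, set against the mean of [target] − [isomer]/ratio, gave a forward constant of 0.345 h⁻¹. The gap from rest then shrinks to 0.0833 of itself, which places the isomer at 28.3% of the product. Hence the rest ratio (the equilibrium constant), [isomer]/[target] once the two stop exchanging, reads 0.394 from alpha at 90 °C, with the scatter of those readings in it.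

Substrate, extrapolated, stands near 0.890% at 6.0 h, so my figure for target is 71.1%. By that ratio I put violet near 71.7%. Grey was dropped: salt, charged equal to substrate, tracks it, so about 0.890% of its charge is left, under the margin of 2 percentage points. Ochre, re-divided by the ratio, totals 89.8%.

For blue the same two passes ran on delta. With isomer 17.4% at 6.00 h and 28.3% at 10.0 h, the forward constant came to 0.0594 h⁻¹, and the ratio to 0.994. Going round once more gave 0.0687 h⁻¹ and 0.781. Either ratio is larger than at 90 °C. Carrying ln(ratio) straight on over the rise of 25 K puts blue between 88.8% and 92.2%. I lean to blue, narrowly, against ochre.

The forecast gave 70.8% now, 70% after violet and 79% after blue, and chose ochre: “so ochre is best”.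

The flask gives 71.5% now, 71.3% after violet and 93.6% after blue; blue gains 22 points and ochre 18 points, so the choice is blue.

    target ⇌ isomer of the product (K = 0.400, k = 0.230 h⁻¹, Ea = 104 kJ mol⁻¹, ΔH = −83.0 kJ mol⁻¹)
    spent carrier + salt in the second phase ⇌ fresh carrier + spent salt in the second phase (K = 7.69, k = 207 M⁻¹ h⁻¹, Ea = 74.0 kJ mol⁻¹, ΔH = −45.0 kJ mol⁻¹)
    substrate + fresh carrier → target + spent carrier (k = 1530 M⁻¹ h⁻¹, Ea = 78.0 kJ mol⁻¹)
    (constants at 90 °C)

A neighbouring flask, charged with 0.96 M of substrate and read at 6.00 h, has the salt in the second phase as its limiting reagent, down to 0.116% of its own charge. One to one, the salt charge of 0.240 M covers 25.0% of the neighbour's substrate, and the rest ratio of 0.394 read from alpha divides that product to give 17.9% as target. This neighbour holds 18.0% target, 6.96% isomer of the product and 75.0% substrate.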